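**Strategy.** The benzene ring is numbered C1 (CH2OH), C2 (Br), C3 (OMe), C4 (OH), C5 (Br), C6 (Br). The C2 bromine lies between C1 and C3 and is meta to the C4 hydroxyl, so electrophilic bromination cannot place it. The route therefore cuts the C1–CH2 and C2–Br bonds together and traces both to a 3-methoxyaryne spanning C1–C2. A TIPS-protected 4-fluoroguaiacol is lithiated between F and OMe, loses LiF, and takes up a silylmethyl Grignard reagent (a masked hydroxymethyl anion) at C1 and a bromine electrophile at C2 in one flask. Oxidation of the C–Si bond and bromination of the two remaining ring C–H positions complete the synthesis.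

Key step: step 3

Remark: the target is achiral, so no stereochemistry has to be set. Reagents that contribute no atom other than hydrogen (bases, fluoride sources) are not numbered.

**Step 1**
Reactants: 1 4-fluoro-2-methoxyphenol; 2 triisopropylsilyl chloride
Product: 3 (4-fluoro-2-methoxyphenoxy)triisopropylsilane
Conditions: TIPSCl, imidazole, DMF, rt
Reagents that add atoms: triisopropylsilyl chloride (2), CC(C)[Si](Cl)(C(C)C)C(C)C
Why: Imidazole-promoted O-silylation of a phenol should proceed cleanly and gives a bulky, non-coordinating ether that tolerates alkyllithium and does not direct metalation.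

**Step 2**
Reactants: 4 (chloromethyl)isopropoxydimethylsilane
Product: 5 (isopropoxydimethylsilyl)methylmagnesium chloride
Conditions: Mg turnings, 1,2-dibromoethane (cat.), THF, reflux then rt; used as a titrated solution
Reagents that add atoms: magnesium, [Mg]
Why: Grignard formation by insertion of magnesium into the C–Cl bond is the standard preparation of this hydroxymethyl-anion equivalent, and the isopropoxy group is hindered enough to resist attack by the reagent on its own silicon.

**Step 3**
Reactants: 3 (4-fluoro-2-methoxyphenoxy)triisopropylsilane; 5 (isopropoxydimethylsilyl)methylmagnesium chloride; 6 1,2-dibromotetrachloroethane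
Product: 10 [3-bromo-4-[(isopropoxydimethylsilyl)methyl]-2-methoxyphenoxy]triisopropylsilane, via aryllithium 7 (not isolated), via 3-methoxyaryne 8 (not isolated), via arylmagnesium chloride 9 (not isolated)
Conditions: s-BuLi (1.05 equiv), THF, −78 °C; 5 (3 equiv), −78 °C to −10 °C; then 6 (4 equiv), −78 °C to rt
Reagents that add atoms: 1,2-dibromotetrachloroethane (6), BrC(Cl)(Cl)C(Cl)(Cl)Br
Why: s-BuLi removes the ring hydrogen flanked by fluorine and methoxy, the most acidic C–H because both neighbours acidify it inductively, to give aryllithium 7, which on warming expels LiF and forms aryne 8 across C1–C2. The C3 methoxy group next to the triple bond polarises and distorts the aryne, so the carbon of 5 attacks C1, the terminus remote from oxygen, and the negative charge of arylmagnesium 9 sits on C2 where the inductive, coordinating OMe stabilises it. Bromine transfer from 6 to 9 with loss of tetrachloroethylene then forms the C2–Br bond, so the step is an aryne carbomagnesiation with electrophilic trapping, the known three-component chemistry of 3-alkoxyarynes with organomagnesium reagents. No ring is closed and no stereocentre is created. The selectivities needed are the site of lithiation, secured by the F/OMe pair and by the bulky TIPS ether that shields its own ortho position, and the regiochemistry of addition, secured by the methoxy group adjacent to the aryne. Excess 5 should outcompete 7 for the aryne, and 6 is used in excess because surplus 5 also consumes it.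

**Step 4**
Reactants: 10 [3-bromo-4-[(isopropoxydimethylsilyl)methyl]-2-methoxyphenoxy]triisopropylsilane
Product: 11 [2-bromo-3-methoxy-4-(triisopropylsilyloxy)phenyl]methanol
Conditions: 30% aq H2O2, KHCO3, THF/MeOH (1:1), rt to 40 °C
Reagents that add atoms: hydrogen peroxide, OO
Why: Tamao oxidation of the alkoxysilane (peroxide adds to silicon, the benzylic carbon migrates from Si to O, the silyl ether hydrolyses) should give the benzylic alcohol, and fluoride is left out so that the aryl TIPS ether and the aryl bromide stay intact.

**Step 5**
Reactants: 11 [2-bromo-3-methoxy-4-(triisopropylsilyloxy)phenyl]methanol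
Product: 12 [2-bromo-3-methoxy-4-(triisopropylsilyloxy)phenyl]methyl acetate
Conditions: Ac2O, pyridine, DMAP (cat.), CH2Cl2, 0 °C to rt
Reagents that add atoms: acetic anhydride, CC(=O)OC(C)=O
Why: DMAP-catalysed acylation of a primary alcohol is reliable, and the ester protects the benzylic oxygen from oxidation and from loss of formaldehyde by ipso attack during the later bromination.

**Step 6**
Reactants: 12 [2-bromo-3-methoxy-4-(triisopropylsilyloxy)phenyl]methyl acetate
Product: 13 (2-bromo-4-hydroxy-3-methoxyphenyl)methyl acetate
Conditions: TBAF (1.2 equiv), AcOH (1.2 equiv), THF, 0 °C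
Reagents that add atoms: none
Why: Fluoride cleaves the aryl Si–O bond, and the acetic acid buffer protonates the phenoxide at once, which should suppress 1,6-elimination of acetate to a quinone methide.

**Step 7**
Reactants: 13 (2-bromo-4-hydroxy-3-methoxyphenyl)methyl acetate
Product: 14 (2,3,6-tribromo-4-hydroxy-5-methoxyphenyl)methyl acetate
Conditions: Br2 (2.3 equiv), NaOAc (3 equiv), AcOH, rt to 40 °C; aq Na2S2O3 work-up
Reagents that add atoms: bromine, BrBr
Why: Electrophilic aromatic bromination should fill C5 (ortho to the free C4 hydroxyl) and then C6 (para to the C3 methoxy), the only ring C–H positions left, while NaOAc removes HBr and any solvolytic exchange at the benzylic carbon in acetic acid simply returns the acetate.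

**Step 8**
Reactants: 14 (2,3,6-tribromo-4-hydroxy-5-methoxyphenyl)methyl acetate
Product: 15 (2,3,6-tribromo-4-hydroxy-5-methoxyphenyl)methanol
Conditions: LiOH (3 equiv), THF/H2O (3:1), 0 °C; then aq NaH2PO4 to pH 5
Reagents that add atoms: none
Why: Saponification of the acetate should release the benzylic alcohol, and because water is the only nucleophile present, even an elimination–addition detour through the quinone methide leads to the same product; alcohol solvents and strong acid are avoided to prevent benzylic ether formation.

**Compound list**
1 | 4-fluoro-2-methoxyphenol | COc1cc(F)ccc1O | starting material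
2 | triisopropylsilyl chloride | CC(C)[Si](Cl)(C(C)C)C(C)C | starting material
3 | (4-fluoro-2-methoxyphenoxy)triisopropylsilane | COc1cc(F)ccc1O[Si](C(C)C)(C(C)C)C(C)C | intermediate
4 | (chloromethyl)isopropoxydimethylsilane | CC(C)O[Si](C)(C)CCl | starting material
5 | (isopropoxydimethylsilyl)methylmagnesium chloride | CC(C)O[Si](C)(C)C[Mg]Cl | intermediate
6 | 1,2-dibromotetrachloroethane | BrC(Cl)(Cl)C(Cl)(Cl)Br | starting material
7 | [6-fluoro-2-methoxy-3-(triisopropylsilyloxy)phenyl]lithium | COc1c([Li])c(F)ccc1O[Si](C(C)C)(C(C)C)C(C)C | intermediate
8 | 3-methoxy-4-(triisopropylsilyloxy)-1,2-didehydrobenzene | COC1=C(O[Si](C(C)C)(C(C)C)C(C)C)C=CC#C1 | intermediate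
9 | [6-[(isopropoxydimethylsilyl)methyl]-2-methoxy-3-(triisopropylsilyloxy)phenyl]magnesium chloride | COc1c(O[Si](C(C)C)(C(C)C)C(C)C)ccc(C[Si](C)(C)OC(C)C)c1[Mg]Cl | intermediate
10 | [3-bromo-4-[(isopropoxydimethylsilyl)methyl]-2-methoxyphenoxy]triisopropylsilane | COc1c(O[Si](C(C)C)(C(C)C)C(C)C)ccc(C[Si](C)(C)OC(C)C)c1Br | intermediate
11 | [2-bromo-3-methoxy-4-(triisopropylsilyloxy)phenyl]methanol | COc1c(O[Si](C(C)C)(C(C)C)C(C)C)ccc(CO)c1Br | intermediate
12 | [2-bromo-3-methoxy-4-(triisopropylsilyloxy)phenyl]methyl acetate | COc1c(O[Si](C(C)C)(C(C)C)C(C)C)ccc(COC(C)=O)c1Br | intermediate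
13 | (2-bromo-4-hydroxy-3-methoxyphenyl)methyl acetate | COc1c(O)ccc(COC(C)=O)c1Br | intermediate
14 | (2,3,6-tribromo-4-hydroxy-5-methoxyphenyl)methyl acetate | COc1c(O)c(Br)c(Br)c(COC(C)=O)c1Br | intermediate
15 | (2,3,6-tribromo-4-hydroxy-5-methoxyphenyl)methanol | COc1c(O)c(Br)c(Br)c(CO)c1Br | target

**Totals.** Total step count: 8. Longest linear sequence: 7 steps (1 → 3 → 10 → 11 → 12 → 13 → 14 → 15; the Grignard reagent 5 joins in step 3 after one step of its own).

**Steps most likely to fail**

Step 3. The aryne may be captured by aryllithium 7 instead of by 5 (biaryl formation). Lithiation may stray to the hydrogen that is ortho to fluorine only, giving the isomeric aryne. Bromine transfer to the hindered arylmagnesium may stay incomplete while surplus 5 uses up the electrophile. The fallback drops the aryne and uses cooperative directed ortho-metalation. It sets out from 2: vanillin F1 is silylated with 2 (imidazole, DMF) to 3-methoxy-4-(triisopropylsilyloxy)benzaldehyde F2, which NaBH4 (THF/EtOH, 0 °C) reduces to [3-methoxy-4-(triisopropylsilyloxy)phenyl]methanol F3. Treatment of F3 with n-BuLi (2.2 equiv, Et2O/TMEDA, 0 °C to rt) should form the alkoxide and then lithiate the ring carbon lying between the OMe and CH2OLi groups, and a quench with 6 at −78 °C should give 11, where the route is rejoined before step 5.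

Step 7. Substitution at C6 may stop short because the methoxy group, flanked on both sides, is twisted and donates poorly. HBr may exchange the benzylic acetate, and attack at C1 para to the phenol may divert material. The fallback moves the benzylic carbon to the aldehyde oxidation level, which has no labile benzylic C–O bond and tolerates Lewis-acid-forced bromination. It sets out from 11: MnO2 (CH2Cl2, rt) should give 2-bromo-3-methoxy-4-(triisopropylsilyloxy)benzaldehyde F4, TBAF (THF, 0 °C) should give 2-bromo-4-hydroxy-3-methoxybenzaldehyde F5, and Br2 with FeBr3 (cat.) in AcOH at 50 °C should give 2,3,6-tribromo-4-hydroxy-5-methoxybenzaldehyde F6. Reduction with NaBH4 (THF/H2O, 0 °C) then comes back to the route at 15.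

Step 8. The phenoxide may expel acetate in a 1,6-elimination, and the quinone methide formed may be captured by another phenoxide instead of by water, which gives oligomers. The fallback replaces acyl cleavage under base by substitution at the benzylic carbon under acid, so that no phenoxide is ever present. It sets out from 14: HBr in AcOH (rt) should convert the acetate into 2,3,5-tribromo-4-(bromomethyl)-6-methoxyphenol F7, and solvolysis of this reactive para-hydroxybenzyl bromide in acetone/H2O (1:1) at rt should give 15.

**Further compounds**
F1 | step 3 | vanillin (4-hydroxy-3-methoxybenzaldehyde) | COc1cc(C=O)ccc1O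
F2 | step 3 | 3-methoxy-4-(triisopropylsilyloxy)benzaldehyde | COc1cc(C=O)ccc1O[Si](C(C)C)(C(C)C)C(C)C
F3 | step 3 | [3-methoxy-4-(triisopropylsilyloxy)phenyl]methanol | COc1cc(CO)ccc1O[Si](C(C)C)(C(C)C)C(C)C
F4 | step 7 | 2-bromo-3-methoxy-4-(triisopropylsilyloxy)benzaldehyde | COc1c(O[Si](C(C)C)(C(C)C)C(C)C)ccc(C=O)c1Br
F5 | step 7 | 2-bromo-4-hydroxy-3-methoxybenzaldehyde | COc1c(O)ccc(C=O)c1Br
F6 | step 7 | 2,3,6-tribromo-4-hydroxy-5-methoxybenzaldehyde | COc1c(O)c(Br)c(Br)c(C=O)c1Br
F7 | step 8 | 2,3,5-tribromo-4-(bromomethyl)-6-methoxyphenol | COc1c(O)c(Br)c(Br)c(CBr)c1Br
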